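(The numbers in the tables were generated by integration from invented constants; the scatter is artificial.)

Time splits these flasks into a quick part and a slow part. By 15.0 min the zeta run has lost nearly all of its starting material, while in the gamma run the reading of intermediate B goes from 75 % to 62 % between 15.0 min and 60.0 min. The quick split is the thing to reckon first.

all flasks: starting material 15 mM

| charge | partner | remark | time |
|---|---|---|---|
| zeta | 13 mM | run made earlier |  |
| gamma | 68 mM | run made earlier |  |
| dawn | 15.0 mM |  | 1.0 h |
| spring | 38.0 mM |  | 1.0 h |
| summer | 94.0 mM |  | 1.0 h |

| run | time / min | side product / % | intermediate C / % | target / % | starting material / % | intermediate B / % | intermediate A / % |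
|---|---|---|---|---|---|---|---|
| zeta | 5.00 | 0 | 0 | 0 | 24 | 33 | 41 |
| zeta | 10.0 | 2 | 0 | 2 | 8 | 37 | 52 |
| zeta | 15.0 | 3 | 3 | 3 | 2 | 36 | 54 |
| zeta | 30.0 | 2 | 0 | 3 | 0 | 42 | 58 |
| zeta | 60.0 | 4 | 1 | 0 | 2 | 38 | 55 |
| gamma | 5.00 | 6 | 2 | 0 | 0 | 73 | 16 |
| gamma | 10.0 | 5 | 2 | 4 | 0 | 76 | 20 |
| gamma | 15.0 | 7 | 4 | 2 | 2 | 75 | 15 |
| gamma | 30.0 | 7 | 0 | 9 | 1 | 68 | 15 |
| gamma | 60.0 | 4 | 3 | 12 | 1 | 62 | 10 |

(standard deviation of a reading: 2 percentage points)

- what may be going on: partner + intermediate A -> intermediate C; partner + intermediate B -> target; starting material -> intermediate A; intermediate C -> intermediate B; starting material + partner -> intermediate B; starting material + partner -> side product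

- which of these there is most of at the end, counted by the starting material in it, dawn (target / intermediate A / intermediate C / intermediate B / side product)
- which of these there is most of at the end, counted by the starting material in it, spring (target / intermediate A / intermediate C / intermediate B / side product)
- which of these there is most of at the end, counted by the starting material in it, summer (target / intermediate A / intermediate C / intermediate B / side product)
- the largest of these amounts at the end, in percent of the starting material charged, dawn
- the largest of these amounts at the end, in percent of the starting material charged, spring
- the largest of these amounts at the end, in percent of the starting material charged, summer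

The bench rule freezes c(partner) at a constant value, which makes the starting material's step with partner pseudo-first-order. Starting material then has two exits, to intermediate A by itself and to intermediate B with partner, and B/A equals c(partner)/K. In gamma, partner stands at 4.53 times the starting material. The readings up to 15.0 min average 17.0 % intermediate A and 74.7 % intermediate B. Partner is frozen at its charge minus half of what intermediate B took, 62.4 mM, and this gives the reading 14.2 mM for K, the crossover concentration of partner at which the two exits take equal shares.

The border shows in zeta, where the partner-to-starting-material ratio is 0.867 and intermediate B has taken 41.5 % of the partner. Freezing at the charge gives intermediate A a share of 52.2 %, but the readings at 15.0 min show 60.0 %. Freezing at the corrected 10.3 mM gives 58.0 %, so the correction is needed there.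

With one such correction, the reckoning here gives intermediate A these shares of the split, before side product and slow drift: dawn 56.0 %, spring 30.4 %, summer 14.0 %.

The forecast, with its own “crossover is near K ≈ 13.5 mM”, includes the slow steps, so its values differ from these shares. It names intermediate A for dawn at 51 % (46 % to 56 %), intermediate B for spring at 65 % (60 % to 71 %), and intermediate B for summer at 64 % (56 % to 71 %).

Dawn ends with intermediate A at 51.0 %, spring with intermediate B at 61.8 %, and summer with intermediate B at 61.3 %, each inside the forecast's range. In summer at 1.00 h, the rate that makes intermediate B is 0.0832 of the rate that takes it away, and its amount has gone from 77.6 % at 0.200 h to 61.3 %. In dawn, the split of 56.0 % reckoned from K stands against 54.4 % of what is not side product held in intermediates A and C at the end, after the slow steps, and intermediate A leads intermediate B by 8 percentage points.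

    partner + intermediate A → intermediate C (k = 0.00170 M⁻¹ s⁻¹)
    partner + intermediate B → target (k = 0.00110 M⁻¹ s⁻¹)
    starting material → intermediate A (k = 0.00270 s⁻¹)
    intermediate C → intermediate B (k = 1.10 × 10⁻⁴ s⁻¹)
    starting material + partner → intermediate B (k = 0.200 M⁻¹ s⁻¹)
    starting material + partner → side product (k = 0.0120 M⁻¹ s⁻¹)

A neighbour of summer charged with 380 mM of partner has a partner-to-starting-material ratio of 25.3, so K with partner frozen at its charge gives the intermediate A exit 3.60 %. That split belongs to the start; after the slow steps the computed flask holds 2.63 % in intermediates A and C together at 1.00 h, and target stands highest at 69.4 %.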